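A one-step world has one arrow, D + J to Q, and the fall of D tells its whole progress. But these runs also show G, the complex with two exchanged, so Q takes a second J, and each exchange must free one ligand, which I call Z.

| setting | maple | larch | flask |
|---|---|---|---|
| D | 2.1 M | 2.1 M | 2.1 M |
| J | 1.47 M | 2.9 M | 1.47 M |
| remark | the very flask that is asked about, followed so far | run made earlier |  |
| time |  |  | 4.0 h |

| run | time / min | D / % | Q / % | G / % |
|---|---|---|---|---|
| maple | 2.00 | 94.7 | 4.3 | 0.5 |
| maple | 6.00 | 87.6 | 10.8 | 0.7 |
| maple | 10.0 | 82.6 | 15.2 | 2.2 |
| maple | 15.0 | 77.1 | 16.8 | 4.9 |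
| maple | 20.0 | 73.6 | 20.2 | 6.1 |
| maple | 30.0 | 70.8 | 21.0 | 6.4 |
| larch | 15.0 | 63.0 | 26.0 | 12.2 |
| larch | 30.0 | 54.0 | 27.0 | 17.8 |
| larch | 50.0 | 52.6 | 26.8 | 20.1 |
| larch | 60.0 | 54.4 | 24.0 | 20.7 |
| larch | 80.0 | 53.2 | 25.4 | 19.4 |
| larch | 90.0 | 53.8 | 26.1 | 21.2 |

(readings scatter by 1 percentage point)

- the reaction counts as stopped when no species that holds the D changes by six tenths of a point or more over the second half of the time

* the state of affairs at 4.0 h: stopped, and by what, or still going (all of D has reacted / forward and back rates have come level / J has run out first / it is still moving)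
* how much of the D has reacted by 4.0 h
* how much Q there is at 4.0 h, in percent of the D charged
* how much G there is at 4.0 h, in percent of the D charged

So Z = Q + 2G, turned into molar from the D charged, and J is its charge minus Z. I follow the exchange quotient C = (Q/D)(Z/J), which climbs as the first step runs forward. Larch is flat from 50.0 min to 90.0 min, and at its last reading Z is 1.44 M with 1.46 M of J still there. So J has not stopped larch, and I take its C as the level at which the first step's forward and back rates match: K = 0.477, a reading with its scatter.

But maple at 30.0 min reads C = 0.277, below K, and its D fell 2.8 percentage points over the last interval, so it is still moving forward. The flask gets 8.00 times that time, so I commit to C reaching K before 4.0 h, in a plain approach to equilibrium.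

The forecast says the same, forward and back rates have come level, with 31.3% reacted, Q 20.9% and G 10.4%; of larch it says “so that plateau is equilibrium rather than J exhaustion”.

The flask gives forward and back rates have come level, with 31.9% reacted, Q 21.1% and G 10.2%.

    D + J ⇌ Z + Q (K = 0.470, k = 2.70 × 10⁻⁴ L mol⁻¹ s⁻¹)
    Q + J ⇌ Z + G (K = 0.730, k = 4.40 × 10⁻⁴ L mol⁻¹ s⁻¹)
    Q → L (k = 1.80 × 10⁻⁶ s⁻¹)

The undoing of Z + Q into D + J is the largest single effect on conversion: without it the flask reaches 64.8%, against 31.9% with it. At 4.00 h the flask stands at C = 0.469, against K of 0.477. A neighbour flask, charged with 0.88 M of J, stands at C = 0.469 at the same time, with D at 77.1%.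

(Readings and results were computed for substances that don't exist, and the scatter is random.)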